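The pyranone C ring is cut at its carbonyl carbon. C4 is a single carbon flanked by the A-ring carbon C4a and the C3=C2 unit, and O1 sits on C8a, ortho to C4a, so C4 can enter as carbon monoxide. In one palladium-catalysed operation an ortho-iodophenol (A ring), CO and a B-ring arylacetylene are joined through C4a–C4 and C4–C3, and the phenol oxygen adds 6-endo to form O1–C2 and close the ring. The iodophenol is 3-(benzyloxy)-2-iodo-4,5,6-trimethoxyphenol; its benzyl ether becomes the protected 5-oxygen, so C3 hydroxylation and one hydrogenolysis finish the synthesis.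

Key step: step 8

Remark: the target has no stereocentre and no hindered axis, so the SMILES defines one achiral compound and no asymmetric step is needed; the only stereocentres in the route belong to a transient racemic epoxide.

Remark on precursor design: the A-ring partner is used as its mono-benzyl ether, not as a free 2-iodoresorcinol. The benzyl group goes on before the second hydroxyl is unveiled, so no statistical protection is needed. It keeps a penta-oxygenated resorcinol out of the hydroxylation, iodination and Pd/CO steps, and it arrives in the flavone as the 5-O-benzyl group that the C3 oxidation requires.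

Step 1
Reactants: 1 2,3,4-trimethoxybenzaldehyde
Product: 2 5-bromo-2,3,4-trimethoxybenzaldehyde
Conditions: NBS (1.05 equiv), DMF, rt, dark
Reagents that add atoms: N-bromosuccinimide O=C1CCC(=O)N1Br
Why: Electrophilic aromatic bromination should go to C5, which is para to the 2-methoxy and ortho to the 4-methoxy group and meta to the formyl group, whereas C6 is ortho to the aldehyde and activated only by the twisted 3-methoxy group.

Step 2
Reactants: 2 5-bromo-2,3,4-trimethoxybenzaldehyde
Product: 4 5-bromo-2,3,4-trimethoxyphenol, via aryl formate 3 (not isolated)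
Conditions: mCPBA, CH2Cl2, 0 °C to rt; aq. NaHCO3/Na2S2O3 wash; then K2CO3 (cat.), MeOH, rt
Reagents that add atoms: 3-chloroperoxybenzoic acid OOC(=O)c1cccc(Cl)c1
Why: Baeyer–Villiger (Dakin-type) oxidation, in which the aryl group carrying ortho- and para-methoxy donors migrates in the Criegee intermediate to give the aryl formate, which mild methanolysis cleaves to the phenol without touching the bromide.

Step 3
Reactants: 4 5-bromo-2,3,4-trimethoxyphenol
Product: 5 1-(benzyloxy)-5-bromo-2,3,4-trimethoxybenzene
Conditions: BnBr, K2CO3, DMF, rt to 50 °C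
Reagents that add atoms: benzyl bromide BrCc1ccccc1
Why: Williamson ether synthesis on the phenoxide, which masks the future 5-oxygen and removes the acidic proton before the organolithium step.

Step 4
Reactants: 5 1-(benzyloxy)-5-bromo-2,3,4-trimethoxybenzene
Product: 8 5-(benzyloxy)-2,3,4-trimethoxyphenol, via aryllithium 6 (not isolated), via dimethyl arylboronate 7 (not isolated)
Conditions: n-BuLi, THF, −78 °C; B(OMe)3, −78 °C to rt; then AcOH, 30% aq. H2O2, 0 °C to rt
Reagents that add atoms: hydrogen peroxide OO (the new oxygen); n-butyllithium [Li]CCCC and trimethyl borate COB(OC)OC (lithium and boron only in intermediates 6 and 7)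
Why: Bromine–lithium exchange at −78 °C is faster than deprotonation of the benzyl ether, and the aryllithium is trapped as the boronate and oxidised by 1,2-aryl migration from boron to oxygen (borylation–oxidation hydroxylation of an aryl halide).

Step 5
Reactants: 8 5-(benzyloxy)-2,3,4-trimethoxyphenol
Product: 9 3-(benzyloxy)-2-iodo-4,5,6-trimethoxyphenol
Conditions: I2, NaHCO3, THF/H2O, 0 °C to rt; Na2S2O3 quench
Reagents that add atoms: iodine II
Why: Electrophilic aromatic iodination of the phenoxide can only occur at the single unsubstituted ring carbon, which lies ortho to the free hydroxyl, and the unactivated benzyl phenyl ring does not compete.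

Step 6
Reactants: 10 3-hydroxy-4,5-dimethoxybenzaldehyde
Product: 11 3-(benzyloxy)-4,5-dimethoxybenzaldehyde
Conditions: BnBr, K2CO3, DMF, rt
Reagents that add atoms: benzyl bromide BrCc1ccccc1
Why: Williamson ether synthesis, which protects the B-ring phenol with the same group used on the A ring so that one final hydrogenolysis frees both.

Step 7
Reactants: 11 3-(benzyloxy)-4,5-dimethoxybenzaldehyde; 12 dimethyl (1-diazo-2-oxopropyl)phosphonate
Product: 13 1-(benzyloxy)-5-ethynyl-2,3-dimethoxybenzene
Conditions: 12 (1.2 equiv), K2CO3, MeOH, 0 °C to rt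
Reagents that add atoms: dimethyl (1-diazo-2-oxopropyl)phosphonate (12) COP(=O)(OC)C(=[N+]=[N-])C(C)=O (supplies the terminal alkyne carbon)
Why: Ohira–Bestmann homologation, in which methanolysis of 12 releases the diazomethylphosphonate anion, which olefinates the aldehyde to a diazoalkene that loses N2 and undergoes a 1,2-hydride shift to the terminal alkyne under conditions mild enough for the benzyl ether.

Step 8
Reactants: 9 3-(benzyloxy)-2-iodo-4,5,6-trimethoxyphenol; 13 1-(benzyloxy)-5-ethynyl-2,3-dimethoxybenzene; 14 carbon monoxide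
Product: 17 5-(benzyloxy)-2-[3-(benzyloxy)-4,5-dimethoxyphenyl]-6,7,8-trimethoxy-4H-chromen-4-one, via hydroxyaryl ynone 15 (not isolated), via diethylamino enone 16 (not isolated)
Conditions: PdCl2(dppf) (5 mol %), CO (10 bar), Et2NH (solvent), 100 °C, autoclave
Reagents that add atoms: carbon monoxide (14) [C-]#[O+]; diethylamine CCNCC (nitrogen only in intermediate 16)
Why: Pd(0) inserts into the C–I bond of 9, CO inserts to give an aroyl–Pd(II) species, and copper-free coupling with the terminal alkyne forms C4a–C4 and C4–C3 in ynone 15. Diethylamine adds to the ynone to give β-amino enone 16, whose β-carbon is attacked by the ortho-phenoxide with loss of the amine, forming O1–C2. The closest known reaction type is the palladium-catalysed carbonylative Sonogashira annulation of 2-iodophenols with terminal alkynes to flavones. The pyranone ring closes in a 6-endo mode (6-endo-dig counted on the ynone, addition–elimination on the enaminone), and no stereocentre is created. The step needs carbonylation to outrun direct coupling and 6-endo closure to outrun 5-exo (aurone) closure: the electron-rich, di-ortho-substituted aryl–Pd favours CO insertion, copper is absent, and the amine adduct leaves the β-carbon as the only electrophilic site. Only one phenol is free because the other oxygen is benzylated, so there is no choice of nucleophile and the hexasubstituted A ring passes through unchanged.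

Step 9
Reactants: 17 5-(benzyloxy)-2-[3-(benzyloxy)-4,5-dimethoxyphenyl]-6,7,8-trimethoxy-4H-chromen-4-one
Product: 19 5-(benzyloxy)-2-[3-(benzyloxy)-4,5-dimethoxyphenyl]-3-hydroxy-6,7,8-trimethoxy-4H-chromen-4-one, via racemic 2,3-epoxide 18 (not isolated)
Conditions: DMDO (acetone solution, 2–3 equiv), CH2Cl2, 0 °C to rt; evaporate; then p-TsOH·H2O (cat.), CH2Cl2, rt
Reagents that add atoms: dimethyldioxirane CC1(C)OO1
Why: Neutral electrophilic epoxidation of the C2=C3 bond by the dioxirane gives epoxide 18, whose two stereocentres form without control (racemic, cis-fused by necessity) and are erased when acid opens the oxirane at C2 (cation stabilised by O1 and the aryl group) and the C3 proton is lost to give the 3-hydroxy enone (flavone-to-flavonol oxidation).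

Step 10
Reactants: 19 5-(benzyloxy)-2-[3-(benzyloxy)-4,5-dimethoxyphenyl]-3-hydroxy-6,7,8-trimethoxy-4H-chromen-4-one
Product: 20 3-demethyldigicitrin, 3,5-dihydroxy-2-(3-hydroxy-4,5-dimethoxyphenyl)-6,7,8-trimethoxy-4H-chromen-4-one
Conditions: H2 (1 atm), 10% Pd/C, EtOAc/MeOH, rt
Reagents that add atoms: none
Why: Catalytic hydrogenolysis should cleave both aryl benzyl ethers in one operation, while the tetrasubstituted vinylogous-ester C2=C3 bond and the five methyl ethers are inert at 1 atm and rt.

Compound list
1 | 2,3,4-trimethoxybenzaldehyde | COc1ccc(C=O)c(OC)c1OC | starting material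
2 | 5-bromo-2,3,4-trimethoxybenzaldehyde | COc1c(Br)cc(C=O)c(OC)c1OC | intermediate
3 | 5-bromo-2,3,4-trimethoxyphenyl formate | COc1c(Br)cc(OC=O)c(OC)c1OC | intermediate (not isolated)
4 | 5-bromo-2,3,4-trimethoxyphenol | COc1c(Br)cc(O)c(OC)c1OC | intermediate
5 | 1-(benzyloxy)-5-bromo-2,3,4-trimethoxybenzene | COc1c(Br)cc(OCc2ccccc2)c(OC)c1OC | intermediate
6 | [5-(benzyloxy)-2,3,4-trimethoxyphenyl]lithium | COc1c([Li])cc(OCc2ccccc2)c(OC)c1OC | intermediate (not isolated)
7 | dimethyl [5-(benzyloxy)-2,3,4-trimethoxyphenyl]boronate | COB(OC)c1cc(OCc2ccccc2)c(OC)c(OC)c1OC | intermediate (not isolated)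
8 | 5-(benzyloxy)-2,3,4-trimethoxyphenol | COc1c(O)cc(OCc2ccccc2)c(OC)c1OC | intermediate
9 | 3-(benzyloxy)-2-iodo-4,5,6-trimethoxyphenol | COc1c(O)c(I)c(OCc2ccccc2)c(OC)c1OC | intermediate
10 | 3-hydroxy-4,5-dimethoxybenzaldehyde | COc1cc(C=O)cc(O)c1OC | starting material
11 | 3-(benzyloxy)-4,5-dimethoxybenzaldehyde | COc1cc(C=O)cc(OCc2ccccc2)c1OC | intermediate
12 | dimethyl (1-diazo-2-oxopropyl)phosphonate | COP(=O)(OC)C(=[N+]=[N-])C(C)=O | starting material
13 | 1-(benzyloxy)-5-ethynyl-2,3-dimethoxybenzene | C#Cc1cc(OC)c(OC)c(OCc2ccccc2)c1 | intermediate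
14 | carbon monoxide | [C-]#[O+] | starting material
15 | 1-[2-(benzyloxy)-6-hydroxy-3,4,5-trimethoxyphenyl]-3-[3-(benzyloxy)-4,5-dimethoxyphenyl]prop-2-yn-1-one | COc1cc(C#CC(=O)c2c(O)c(OC)c(OC)c(OC)c2OCc2ccccc2)cc(OCc2ccccc2)c1OC | intermediate (not isolated)
16 | (E)-1-[2-(benzyloxy)-6-hydroxy-3,4,5-trimethoxyphenyl]-3-[3-(benzyloxy)-4,5-dimethoxyphenyl]-3-(diethylamino)prop-2-en-1-one (E isomer drawn; the geometry is lost on ring closure) | CCN(CC)/C(=C/C(=O)c1c(O)c(OC)c(OC)c(OC)c1OCc1ccccc1)c1cc(OC)c(OC)c(OCc2ccccc2)c1 | intermediate (not isolated)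
17 | 5-(benzyloxy)-2-[3-(benzyloxy)-4,5-dimethoxyphenyl]-6,7,8-trimethoxy-4H-chromen-4-one | COc1cc(-c2cc(=O)c3c(OCc4ccccc4)c(OC)c(OC)c(OC)c3o2)cc(OCc2ccccc2)c1OC | intermediate
18 | rac-6-(benzyloxy)-1a-[3-(benzyloxy)-4,5-dimethoxyphenyl]-3,4,5-trimethoxy-1a,7a-dihydro-7H-oxireno[2,3-b]chromen-7-one (2,3-epoxide of 17, cis-fused, racemic; one enantiomer drawn) | O=C1c2c(OCc3ccccc3)c(OC)c(OC)c(OC)c2O[C@]2(c3cc(OC)c(OC)c(OCc4ccccc4)c3)O[C@H]12 | intermediate (not isolated)
19 | 5-(benzyloxy)-2-[3-(benzyloxy)-4,5-dimethoxyphenyl]-3-hydroxy-6,7,8-trimethoxy-4H-chromen-4-one | COc1cc(-c2oc3c(OC)c(OC)c(OC)c(OCc4ccccc4)c3c(=O)c2O)cc(OCc2ccccc2)c1OC | intermediate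
20 | 3-demethyldigicitrin, 3,5-dihydroxy-2-(3-hydroxy-4,5-dimethoxyphenyl)-6,7,8-trimethoxy-4H-chromen-4-one (achiral) | COc1cc(-c2oc3c(OC)c(OC)c(OC)c(O)c3c(=O)c2O)cc(O)c1OC | target

Total step count: 10. Longest linear sequence: 8 steps (steps 1–5, 8, 9, 10); the alkyne branch (steps 6–7) joins at step 8.

Steps most likely to fail

Step 8. Oxidative addition at the electron-rich, di-ortho-oxygenated C–I bond may be slow. Direct CO-free coupling to a benzofuran, capture of the aroyl–palladium by diethylamine as an amide, or 5-exo closure to the aurone could then overtake the annulation. The fallback brings C4 in as a formyl carbon instead of CO and sets out from phenol 8 and alkyne 13. Magnesium-mediated ortho-formylation of 8 (MgCl2, Et3N, paraformaldehyde, MeCN, reflux) at its only free ring position should give 2-(benzyloxy)-6-hydroxy-3,4,5-trimethoxybenzaldehyde F1. Alkyne 13 is deprotonated (n-BuLi, THF, −78 °C) to the lithium acetylide of 13 F2, which is used in excess (2.2 equiv) and adds to F1 to give racemic 1-[2-(benzyloxy)-6-hydroxy-3,4,5-trimethoxyphenyl]-3-[3-(benzyloxy)-4,5-dimethoxyphenyl]prop-2-yn-1-ol F3 after NH4Cl work-up. MnO2 (CH2Cl2, rt) should oxidise this benzylic, propargylic alcohol to ynone 15, and Et2NH in EtOH at reflux closes 15 through 16 to flavone 17, where the route is rejoined; steps 5 and 8 are bypassed.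

Step 9. The C2=C3 bond is part of a vinylogous ester and is a poor nucleophile, so epoxidation may stall while the dioxirane slowly attacks the electron-rich rings or the benzylic C–H bonds, and the epoxide may open along other paths. The fallback sets out from 17 and replaces oxygen transfer to the alkene by C3 metalation. LDA (THF, −78 °C) should remove the C3 proton to give the 3-lithio derivative of 17 F4, trimethyl borate traps it as the dimethyl flavon-3-ylboronate F5, and AcOH/H2O2 in the same flask oxidises the C–B bond to give flavonol 19, where the route is rejoined.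

Step 5. The penta-oxygenated phenol may be oxidised by the halogenating agent instead of being substituted, or substitution at the carbon flanked by two oxygens may be sluggish. The fallback sets out from 8 and installs iodine by directed ortho-metalation. MOMCl/iPr2NEt (CH2Cl2) gives 1-(benzyloxy)-2,3,4-trimethoxy-5-(methoxymethoxy)benzene F6, and n-BuLi (THF, −78 to 0 °C) lithiates the position between the two directing oxygens to give the aryllithium F7. Iodine then gives 1-(benzyloxy)-2-iodo-4,5,6-trimethoxy-3-(methoxymethoxy)benzene F8, and dilute HCl in MeOH (40 °C) removes the acetal while the benzyl ether stays, returning to the route at 9.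

Further compounds
F1 | step 8 | 2-(benzyloxy)-6-hydroxy-3,4,5-trimethoxybenzaldehyde | O=Cc1c(O)c(OC)c(OC)c(OC)c1OCc1ccccc1
F2 | step 8 | lithium acetylide of 13, {[3-(benzyloxy)-4,5-dimethoxyphenyl]ethynyl}lithium | [Li]C#Cc1cc(OC)c(OC)c(OCc2ccccc2)c1
F3 | step 8 | racemic 1-[2-(benzyloxy)-6-hydroxy-3,4,5-trimethoxyphenyl]-3-[3-(benzyloxy)-4,5-dimethoxyphenyl]prop-2-yn-1-ol | OC(C#Cc1cc(OC)c(OC)c(OCc2ccccc2)c1)c1c(O)c(OC)c(OC)c(OC)c1OCc1ccccc1
F4 | step 9 | 3-lithio derivative of 17 | COc1cc(-c2oc3c(OC)c(OC)c(OC)c(OCc4ccccc4)c3c(=O)c2[Li])cc(OCc2ccccc2)c1OC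
F5 | step 9 | dimethyl {5-(benzyloxy)-2-[3-(benzyloxy)-4,5-dimethoxyphenyl]-6,7,8-trimethoxy-4-oxo-4H-chromen-3-yl}boronate | COc1cc(-c2oc3c(OC)c(OC)c(OC)c(OCc4ccccc4)c3c(=O)c2B(OC)OC)cc(OCc2ccccc2)c1OC
F6 | step 5 | 1-(benzyloxy)-2,3,4-trimethoxy-5-(methoxymethoxy)benzene | COCOc1cc(OCc2ccccc2)c(OC)c(OC)c1OC
F7 | step 5 | [2-(benzyloxy)-3,4,5-trimethoxy-6-(methoxymethoxy)phenyl]lithium | COCOc1c([Li])c(OCc2ccccc2)c(OC)c(OC)c1OC
F8 | step 5 | 1-(benzyloxy)-2-iodo-4,5,6-trimethoxy-3-(methoxymethoxy)benzene | COCOc1c(I)c(OCc2ccccc2)c(OC)c(OC)c1OC
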